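Ring A is cut at C7–C8 and C5–C6. Its C5 and C7 hydroxyls sit where the carbonyls of a folded triketide would be, and the C6 substituent, with its carbinol γ to C7, is what a γ-butyrolactone leaves when its acyl carbon becomes C7 and its α-carbon C6. The precursor is a 4-pyranone holding ring B, O1, C2–C4, C4a and C8a, with an ester carbon (future C5) on C4a and a homoprenyl chain whose first CH2 becomes C8. Lateral acylation by the (R)-lactone and Dieckmann closure then complete ring A, both side chains placed, in one operation. Ring B is carried as silyl ethers.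

Key step: step 7

Assumption: the stereocentre of the SMILES is read as (R); it is taken from commercial (R)-5-oxotetrahydrofuran-2-carboxylic acid and is not touched afterwards. Chromone numbering is used for the target and for the atoms that end up in it.

Design note: ring B is protected as triisopropylsilyl ethers. They tolerate the amide base, and their bulk disfavours attack of the ortho oxygen on the arylacetyl chloride. They are removed by fluoride, so the prenyl and 2-hydroxy-3-methylbut-3-enyl groups next to free phenols never meet acid. A silyl group lost or shifted under the basic conditions of step 7 would be removed in step 8 in any case.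

Step 1
Reactants: 1 methyl acetoacetate; 2 prenyl bromide (1-bromo-3-methylbut-2-ene)
Product: 3 methyl 7-methyl-3-oxooct-6-enoate
Conditions: NaH, THF, 0 °C; n-BuLi, 0 °C; 2, 0 °C to rt; 1 M HCl
Reagents that add atoms: none
Why: Double deprotonation gives the acetoacetate dianion, whose terminal carbon is the more nucleophilic site, so the allylic bromide is taken up there by SN2 substitution (γ-alkylation of a β-keto ester dianion); no stereocentre is formed.

Step 2
Reactants: 4 2,4-dihydroxyphenylacetic acid
Product: 6 2,4-bis(triisopropylsilyloxy)phenylacetic acid, via silyl ester 5 (not isolated)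
Conditions: iPr3SiCl, imidazole, DMF, rt to 40 °C; then K2CO3, THF/MeOH/H2O, 0 °C to rt; 1 M HCl to pH 4
Reagents that add atoms: chlorotriisopropylsilane, CC(C)[Si](Cl)(C(C)C)C(C)C
Why: Imidazole-promoted silylation covers both phenols and the acid, and the silyl ester, far more labile than an aryl silyl ether, is then hydrolysed selectively by mild aqueous carbonate.

Step 3
Reactants: 6 2,4-bis(triisopropylsilyloxy)phenylacetic acid; 3 methyl 7-methyl-3-oxooct-6-enoate
Product: 8 methyl 2-{[2,4-bis(triisopropylsilyloxy)phenyl]acetyl}-7-methyl-3-oxooct-6-enoate, via acid chloride 7 (not isolated)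
Conditions: (COCl)2, N,N-dimethylformamide (cat.), CH2Cl2, 0 °C to rt, volatiles removed; then 3, MgCl2, pyridine, CH2Cl2, 0 °C to rt; 1 M HCl wash
Reagents that add atoms: none
Why: The acid chloride acylates the chelated magnesium enolate of 3 on carbon (soft enolisation with MgCl2 and pyridine, C-acylation of a β-keto ester); the new methine is enolised, so no defined stereocentre arises.

Step 4
Reactants: 8 methyl 2-{[2,4-bis(triisopropylsilyloxy)phenyl]acetyl}-7-methyl-3-oxooct-6-enoate
Product: 10 methyl 5-[2,4-bis(triisopropylsilyloxy)phenyl]-2-(4-methylpent-3-enyl)-4-oxo-4H-pyran-3-carboxylate, via enaminone 9 (not isolated)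
Conditions: Me2NCH(OMe)2, toluene, 80 °C
Reagents that add atoms: N,N-dimethylformamide dimethyl acetal, COC(OC)N(C)C
Why: The amide acetal should condense at the aryl-activated benzylic methylene, as in the deoxybenzoin route to isoflavones, and the enol oxygen of the neighbouring alkyl ketone then displaces dimethylamine by conjugate addition–elimination to close the 4-pyranone (enaminone cyclisation of a 2-acyl-1,3-dicarbonyl compound).

Step 5
Reactants: 11 (R)-5-oxotetrahydrofuran-2-carboxylic acid
Product: 13 (R)-5-acetyldihydrofuran-2(3H)-one, via acid chloride 12 (not isolated)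
Conditions: (COCl)2, N,N-dimethylformamide (cat.), CH2Cl2, 0 °C to rt, volatiles removed; then Me2Zn (0.6 equiv), Pd(PPh3)4 (cat.), THF, 0 °C to rt
Reagents that add atoms: dimethylzinc, C[Zn]C
Why: Zerovalent palladium inserts into the C–Cl bond of 12 and the acyl complex is methylated by the zinc reagent (Negishi acylation) under neutral conditions, so the lactone and the stereocentre next to the new ketone are untouched and the (R) configuration of 11 is carried over.

Step 6
Reactants: 13 (R)-5-acetyldihydrofuran-2(3H)-one
Product: 14 (R)-5-(prop-1-en-2-yl)dihydrofuran-2(3H)-one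
Conditions: Zn, CH2Br2, TiCl4, THF, 0 °C (reagent pre-formed); then 13, CH2Cl2, 0 °C to rt; aqueous work-up
Reagents that add atoms: dibromomethane, BrCBr
Why: The non-basic titanium–zinc methylene reagent (Takai–Lombardo methylenation) converts the ketone into the 1,1-disubstituted alkene in preference to the lactone carbonyl and without enolising the neighbouring stereocentre, which therefore keeps its (R) configuration.

Step 7
Reactants: 10 methyl 5-[2,4-bis(triisopropylsilyloxy)phenyl]-2-(4-methylpent-3-enyl)-4-oxo-4H-pyran-3-carboxylate; 14 (R)-5-(prop-1-en-2-yl)dihydrofuran-2(3H)-one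
Product: 16 3-[2,4-bis(triisopropylsilyloxy)phenyl]-5,7-dihydroxy-6-[(2R)-2-hydroxy-3-methylbut-3-enyl]-8-(3-methylbut-2-enyl)-4H-chromen-4-one, via open-chain hydroxy ketone 15 (not isolated)
Conditions: LiN(iPr)2 (1.1 equiv), THF, −78 °C, 10 added slowly; 14 (1.3 equiv), −78 to −40 °C; LiN(iPr)2 (2.3 equiv), −78 to 0 °C; AcOH quench
Reagents that add atoms: none
Why: Proposed new method: LiN(iPr)2 removes a proton from the CH2 on pyranone C2 (future C8), which is γ to both the ring ketone and the ester, and this delocalised carbanion adds to the lactone carbonyl; the lactol alkoxide opens at the acyl C–O bond (C7–C8 formed, carbinol released as its alkoxide), the second charge of base turns the resulting C8 enolate into a C6/C8 dianion, and its C6 terminus attacks the neighbouring ester (C5–C6 formed), after which loss of methoxide and enolisation give the aromatic 5,7-diol. The closest known reaction types are the Staunton–Weinreb annulation of lateral toluate anions, lateral acylation of 2-alkyl-4-pyranones, terminal acylation of β-dicarbonyl dianions and base-induced Claisen cyclisation of pyranone-masked polyketide chains. Ring A closes by a 6-exo-trig Dieckmann-type attack of an enolate carbon on the ester carbonyl, made irreversible by aromatisation. No stereocentre is created: C8 is stereogenic only in passing, and the (R)-carbinol of 14 is kept because only the acyl C–O bond breaks and that carbon carries no acidic hydrogen. The step needs acylation of the lateral anion to outrun its conjugate addition to unreacted pyranone, which slow addition of 10 to cold base and the low acidity of the lactone relative to the anion should secure. It also needs closure through C6 and not through the enolate oxygen (closure from C8 would require a four-membered ring), which the dianion favours by reacting at its last-formed, most basic carbon; the positions of the two side chains follow from the connectivity of 10 and 14.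

Step 8
Reactants: 16 3-[2,4-bis(triisopropylsilyloxy)phenyl]-5,7-dihydroxy-6-[(2R)-2-hydroxy-3-methylbut-3-enyl]-8-(3-methylbut-2-enyl)-4H-chromen-4-one
Product: 17 3-(2,4-dihydroxyphenyl)-5,7-dihydroxy-6-[(2R)-2-hydroxy-3-methylbut-3-enyl]-8-(3-methylbut-2-enyl)-4H-chromen-4-one (CNP0408283.2)
Conditions: Bu4NF, AcOH, THF, 0 °C to rt
Reagents that add atoms: none
Why: Fluoride attacks silicon and releases the two phenoxides (desilylation of aryl silyl ethers) under buffered conditions free of strong acid, so the prenyl group, the allylic alcohol with its (R) centre and the ortho phenols are not drawn into cyclisation.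

Compound list
1 | methyl acetoacetate | COC(=O)CC(C)=O | starting material
2 | prenyl bromide (1-bromo-3-methylbut-2-ene) | CC(C)=CCBr | starting material
3 | methyl 7-methyl-3-oxooct-6-enoate | COC(=O)CC(=O)CCC=C(C)C | intermediate
4 | 2,4-dihydroxyphenylacetic acid | OC(=O)Cc1ccc(O)cc1O | starting material
5 | triisopropylsilyl 2,4-bis(triisopropylsilyloxy)phenylacetate | CC(C)[Si](OC(=O)Cc1ccc(O[Si](C(C)C)(C(C)C)C(C)C)cc1O[Si](C(C)C)(C(C)C)C(C)C)(C(C)C)C(C)C | intermediate
6 | 2,4-bis(triisopropylsilyloxy)phenylacetic acid | OC(=O)Cc1ccc(O[Si](C(C)C)(C(C)C)C(C)C)cc1O[Si](C(C)C)(C(C)C)C(C)C | intermediate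
7 | 2,4-bis(triisopropylsilyloxy)phenylacetyl chloride | O=C(Cl)Cc1ccc(O[Si](C(C)C)(C(C)C)C(C)C)cc1O[Si](C(C)C)(C(C)C)C(C)C | intermediate
8 | methyl 2-{[2,4-bis(triisopropylsilyloxy)phenyl]acetyl}-7-methyl-3-oxooct-6-enoate (drawn as the triketo tautomer; central carbon enolised) | COC(=O)C(C(=O)Cc1ccc(O[Si](C(C)C)(C(C)C)C(C)C)cc1O[Si](C(C)C)(C(C)C)C(C)C)C(=O)CCC=C(C)C | intermediate
9 | methyl 2-{2-[2,4-bis(triisopropylsilyloxy)phenyl]-3-(dimethylamino)prop-2-enoyl}-7-methyl-3-oxooct-6-enoate (double-bond geometry immaterial, either isomer cyclises) | COC(=O)C(C(=O)C(=CN(C)C)c1ccc(O[Si](C(C)C)(C(C)C)C(C)C)cc1O[Si](C(C)C)(C(C)C)C(C)C)C(=O)CCC=C(C)C | intermediate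
10 | methyl 5-[2,4-bis(triisopropylsilyloxy)phenyl]-2-(4-methylpent-3-enyl)-4-oxo-4H-pyran-3-carboxylate | COC(=O)c1c(CCC=C(C)C)occ(-c2ccc(O[Si](C(C)C)(C(C)C)C(C)C)cc2O[Si](C(C)C)(C(C)C)C(C)C)c1=O | intermediate
11 | (R)-5-oxotetrahydrofuran-2-carboxylic acid | OC(=O)[C@H]1CCC(=O)O1 | starting material
12 | (R)-5-oxotetrahydrofuran-2-carbonyl chloride | O=C(Cl)[C@H]1CCC(=O)O1 | intermediate
13 | (R)-5-acetyldihydrofuran-2(3H)-one | CC(=O)[C@H]1CCC(=O)O1 | intermediate
14 | (R)-5-(prop-1-en-2-yl)dihydrofuran-2(3H)-one | C=C(C)[C@H]1CCC(=O)O1 | intermediate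
15 | methyl 5-[2,4-bis(triisopropylsilyloxy)phenyl]-2-[(9R)-9-hydroxy-2,10-dimethyl-6-oxoundeca-2,10-dien-5-yl]-4-oxo-4H-pyran-3-carboxylate (both epimers at the carbon bearing the prenyl group; present as its lithium enolate and alkoxide) | COC(=O)c1c(C(CC=C(C)C)C(=O)CC[C@@H](O)C(C)=C)occ(-c2ccc(O[Si](C(C)C)(C(C)C)C(C)C)cc2O[Si](C(C)C)(C(C)C)C(C)C)c1=O | intermediate
16 | 3-[2,4-bis(triisopropylsilyloxy)phenyl]-5,7-dihydroxy-6-[(2R)-2-hydroxy-3-methylbut-3-enyl]-8-(3-methylbut-2-enyl)-4H-chromen-4-one | C=C(C)[C@H](O)Cc1c(O)c(CC=C(C)C)c2occ(-c3ccc(O[Si](C(C)C)(C(C)C)C(C)C)cc3O[Si](C(C)C)(C(C)C)C(C)C)c(=O)c2c1O | intermediate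
17 | 3-(2,4-dihydroxyphenyl)-5,7-dihydroxy-6-[(2R)-2-hydroxy-3-methylbut-3-enyl]-8-(3-methylbut-2-enyl)-4H-chromen-4-one | C=C(C)[C@H](O)Cc1c(O)c(CC=C(C)C)c2occ(-c3ccc(O)cc3O)c(=O)c2c1O | target

Total step count: 8. Longest linear sequence: 5 steps (step 1 or step 2, then steps 3, 4, 7 and 8); the lactone branch (steps 5 and 6) joins at step 7.

Steps most likely to fail

Step 7, the one new method of the route. The lateral anion may be quenched by proton transfer from the acidic acylation product, or it may add in conjugate fashion to unreacted pyranone. Ring closure may also take place through the enolate oxygen (α-pyranone formation) instead of through C6. The fallback makes the two C–C bonds in separate reactions of established type with an open-chain acyl donor; it sets out from 14 and 10 and comes back to the route at 17. Lactone 14 is opened with MeNHOMe·HCl and AlMe3 (CH2Cl2, 0 °C) to the hydroxy Weinreb amide (4R)-4-hydroxy-N-methoxy-N,5-dimethylhex-5-enamide F1. This is silylated without delay (t-BuMe2SiCl, imidazole, DMF) to (4R)-4-(tert-butyldimethylsilyloxy)-N-methoxy-N,5-dimethylhex-5-enamide F2. The lateral lithium anion of 10 (LiN(iPr)2, THF, −78 °C) is acylated by F2. The chelated tetrahedral adduct of the Weinreb amide persists until the quench, so the acidic product cannot consume the anion. The ketone obtained is methyl 5-[2,4-bis(triisopropylsilyloxy)phenyl]-2-[(9R)-9-(tert-butyldimethylsilyloxy)-2,10-dimethyl-6-oxoundeca-2,10-dien-5-yl]-4-oxo-4H-pyran-3-carboxylate F3. A separate base-induced Claisen cyclisation (LiN(SiMe3)2 or NaH, THF, 0 °C to rt), the established way of folding pyranone-masked polyketide chains into phloroglucinol rings, should give 3-[2,4-bis(triisopropylsilyloxy)phenyl]-6-[(2R)-2-(tert-butyldimethylsilyloxy)-3-methylbut-3-enyl]-5,7-dihydroxy-8-(3-methylbut-2-enyl)-4H-chromen-4-one F4. Bu4NF/AcOH as in step 8 then removes all three silyl groups to give 17.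

Step 4. Aminomethylenation may take place at the alkyl methylene next to the other ketone instead of at the benzylic one. The enol may be O-methylated by the acetal, or the tricarbonyl may be deacylated by the methanol and dimethylamine that are released. The fallback sets out from 8 and comes back at 10. Two equivalents of LiN(iPr)2 (THF, −78 to 0 °C) convert 8 into its dianion, the second deprotonation settling at the benzylic carbon under equilibrating conditions. Terminal formylation of this dianion with ethyl formate gives methyl 2-{2-[2,4-bis(triisopropylsilyloxy)phenyl]-3-oxopropanoyl}-7-methyl-3-oxooct-6-enoate F5. Acid-catalysed cyclodehydration of this 1,3,5-tricarbonyl compound (p-toluenesulfonic acid, toluene, rt to 50 °C) closes the 4-pyranone 10. No amine or alkylating acetal is present, and the site of the one-carbon unit is set by the order of deprotonation.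

Step 3. The arylacetyl chloride may lose HCl to a ketene that dimerises, or it may acylate its own ortho silyl ether oxygen (lactonisation with loss of that protecting group). The enolate may also be acylated on oxygen. The fallback reverses the roles of the two fragments; it sets out from 6 and comes back at 8. Acid 6 is activated with 1,1'-carbonyldiimidazole (THF, rt) to 1-{[2,4-bis(triisopropylsilyloxy)phenyl]acetyl}-1H-imidazole F6. Decarboxylative Claisen condensation with Mg(O2CCH2CO2Me)2 gives methyl 4-[2,4-bis(triisopropylsilyloxy)phenyl]-3-oxobutanoate F7. Its magnesium enolate (MgCl2, pyridine, CH2Cl2) is C-acylated with 5-methylhex-4-enoyl chloride F8, made from commercial 5-methylhex-4-enoic acid and (COCl)2, to give 8. An aliphatic acid chloride without a neighbouring oxygen substituent cannot lactonise.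

Further compounds
F1 | step 7 | (4R)-4-hydroxy-N-methoxy-N,5-dimethylhex-5-enamide | C=C(C)[C@H](O)CCC(=O)N(C)OC
F2 | step 7 | (4R)-4-(tert-butyldimethylsilyloxy)-N-methoxy-N,5-dimethylhex-5-enamide | C=C(C)[C@H](O[Si](C)(C)C(C)(C)C)CCC(=O)N(C)OC
F3 | step 7 | methyl 5-[2,4-bis(triisopropylsilyloxy)phenyl]-2-[(9R)-9-(tert-butyldimethylsilyloxy)-2,10-dimethyl-6-oxoundeca-2,10-dien-5-yl]-4-oxo-4H-pyran-3-carboxylate | COC(=O)c1c(C(CC=C(C)C)C(=O)CC[C@@H](O[Si](C)(C)C(C)(C)C)C(C)=C)occ(-c2ccc(O[Si](C(C)C)(C(C)C)C(C)C)cc2O[Si](C(C)C)(C(C)C)C(C)C)c1=O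
F4 | step 7 | 3-[2,4-bis(triisopropylsilyloxy)phenyl]-6-[(2R)-2-(tert-butyldimethylsilyloxy)-3-methylbut-3-enyl]-5,7-dihydroxy-8-(3-methylbut-2-enyl)-4H-chromen-4-one | C=C(C)[C@H](O[Si](C)(C)C(C)(C)C)Cc1c(O)c(CC=C(C)C)c2occ(-c3ccc(O[Si](C(C)C)(C(C)C)C(C)C)cc3O[Si](C(C)C)(C(C)C)C(C)C)c(=O)c2c1O
F5 | step 4 | methyl 2-{2-[2,4-bis(triisopropylsilyloxy)phenyl]-3-oxopropanoyl}-7-methyl-3-oxooct-6-enoate | COC(=O)C(C(=O)C(C=O)c1ccc(O[Si](C(C)C)(C(C)C)C(C)C)cc1O[Si](C(C)C)(C(C)C)C(C)C)C(=O)CCC=C(C)C
F6 | step 3 | 1-{[2,4-bis(triisopropylsilyloxy)phenyl]acetyl}-1H-imidazole | O=C(Cc1ccc(O[Si](C(C)C)(C(C)C)C(C)C)cc1O[Si](C(C)C)(C(C)C)C(C)C)n1ccnc1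
F7 | step 3 | methyl 4-[2,4-bis(triisopropylsilyloxy)phenyl]-3-oxobutanoate | COC(=O)CC(=O)Cc1ccc(O[Si](C(C)C)(C(C)C)C(C)C)cc1O[Si](C(C)C)(C(C)C)C(C)C
F8 | step 3 | 5-methylhex-4-enoyl chloride | CC(C)=CCCC(=O)Cl
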